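**Plan**
Locants (cembrane type): ring C1–C14; C1 bears C15(CH3)2–O, C3 the ether oxygen (oxolane O–C3–C2–C1–C15), C4 the C18H2O arm, C8 the C19 aldehyde, C12 the C20 methyl.
Retrosynthetic cuts, in order: malonate ester at O18; C12–C13, with a boron atom placed between the two carbons (15-membered boracycle); O–C15 of the oxolane; C3–C4 (aldol); C7=C8 (HWE); C1–C15 (1,4-addition).
Enabling feature: C12 is the methyl-bearing sp2 carbon of the C11=C12 olefin and C13 its allylic ring CH2, so an alkenyl C12 and an alkyl C13 can share one boron atom; an iodine-induced 1,2-shift and B/I elimination contract that ring to the 14-membered carbocycle and expel boron.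
Forward: fragment A (C1–C3, C13–C17, boron on C13) and fragment B (C4–C12, C18–C20, (E)-12-iodoalkene) are joined by aldol at C3–C4; the oxolane forms first (alkoxymercuration), the 14-membered ring second (ring contraction); desilylation, allylic oxidation and malonylation finish.
Stereochemistry: C1 from Rh/(R)-BINAP 1,4-addition; C3 and C4 from the (S)-4-benzyloxazolidinone syn-aldol; 7E from the HWE reaction; 11Z from the hydrozirconation-derived (E)-iodoalkene by stereospecific inversion in the ring contraction.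

Key step: step 16

Remark: allyl hydrogen malonate (30) is treated as a purchasable reagent; it is otherwise available in one operation from Meldrum's acid and allyl alcohol.

Step 1
Reactants: 1 5,6-dihydro-2H-pyran-2-one; 2 isopropenylboronic acid pinacol ester
Product: 3 (R)-4-(prop-1-en-2-yl)oxan-2-one
Conditions: [RhCl(cod)]2 (2.5 mol%), (R)-BINAP (6 mol%), KOH (0.5 equiv), dioxane/H2O 10:1, 50 °C
Reagents that add atoms: none
Why: Hayashi–Miyaura rhodium-catalysed asymmetric 1,4-addition of an alkenylboron reagent to an unsaturated lactone; the Rh–(R)-BINAP alkenyl complex is expected to add to the face that gives (R)-C1, by analogy with (S)-BINAP giving (S)-4-aryl lactones.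

Step 2
Reactants: 3 (R)-4-(prop-1-en-2-yl)oxan-2-one
Product: 4 (3R)-5-hydroxy-N-methoxy-N-methyl-3-(prop-1-en-2-yl)pentanamide
Conditions: MeNH(OMe)·HCl, Me3Al, CH2Cl2, 0 °C → rt
Reagents that add atoms: N,O-dimethylhydroxylamine hydrochloride, CNOC.Cl
Why: Weinreb aminolysis of the δ-lactone by the aluminium amide frees the C13 hydroxyl and holds C3 at a level that DIBAL-H later turns into the aldehyde.

Step 3
Reactants: 4 (3R)-5-hydroxy-N-methoxy-N-methyl-3-(prop-1-en-2-yl)pentanamide
Product: 5 (3S)-5-iodo-N-methoxy-N-methyl-3-(prop-1-en-2-yl)pentanamide (same spatial arrangement; the descriptor changes with the iodine)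
Conditions: I2, PPh3, imidazole, CH2Cl2, 0 °C
Reagents that add atoms: iodine, II
Why: Appel-type iodination of the primary alcohol by SN2 at C13 should leave amide, olefin and stereocentre untouched.

Step 4
Reactants: 5 (3S)-5-iodo-N-methoxy-N-methyl-3-(prop-1-en-2-yl)pentanamide
Product: 6 (3R)-N-methoxy-N-methyl-3-(prop-1-en-2-yl)-5-(4,4,5,5-tetramethyl-1,3,2-dioxaborolan-2-yl)pentanamide
Conditions: B2pin2, CuI (10 mol%), PPh3 (13 mol%), LiOMe, DMF, rt
Reagents that add atoms: bis(pinacolato)diboron, CC1(C)OB(OC1(C)C)B1OC(C)(C)C(C)(C)O1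
Why: Copper-catalysed borylation of a primary alkyl iodide installs the boron that later becomes the extruded ring atom; a C13 radical or organocopper has only 4-exo or 5-endo modes toward the isopropenyl group and should not cyclise.

Step 5
Reactants: 6 (3R)-N-methoxy-N-methyl-3-(prop-1-en-2-yl)-5-(4,4,5,5-tetramethyl-1,3,2-dioxaborolan-2-yl)pentanamide
Product: 7 (3R)-3-(prop-1-en-2-yl)-5-(4,4,5,5-tetramethyl-1,3,2-dioxaborolan-2-yl)pentanal (fragment A)
Conditions: DIBAL-H, THF, −78 °C; aq. Rochelle salt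
Reagents that add atoms: none
Why: DIBAL-H reduction of a Weinreb amide stops at the chelated hemiaminal and releases the aldehyde on work-up; the alkyl pinacol boronate should tolerate the hydride at −78 °C.

Step 6
Reactants: 8 (S)-4-benzyloxazolidin-2-one; 9 hex-5-enoyl chloride
Product: 10 (S)-4-benzyl-3-(hex-5-enoyl)oxazolidin-2-one
Conditions: n-BuLi, THF, −78 °C; then 9, −78 → 0 °C
Reagents that add atoms: none
Why: N-acylation of the lithiated Evans oxazolidinone with an acid chloride.

Step 7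
Reactants: 10 (S)-4-benzyl-3-(hex-5-enoyl)oxazolidin-2-one
Product: 11 5-[(S)-4-benzyl-2-oxooxazolidin-3-yl]-5-oxopentanal
Conditions: O3, CH2Cl2, −78 °C; then PPh3, −78 °C → rt
Reagents that add atoms: ozone, [O-][O+]=O
Why: Ozonolysis of the only olefin with reductive work-up gives the C7 aldehyde; imide and benzyl group are inert at −78 °C.

Step 8
Reactants: 12 pent-3-yn-1-ol
Product: 13 (E)-4-iodopent-3-en-1-ol
Conditions: Cp2Zr(H)Cl (2.3 equiv), THF, rt; then I2, 0 °C
Reagents that add atoms: iodine, II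
Why: Hydrozirconation of the 2-alkyne (syn addition, zirconium settling on the methyl-bearing carbon, one equivalent spent on the hydroxyl) and iodinolysis with retention should give the (E)-iodoalkene.

Step 9
Reactants: 13 (E)-4-iodopent-3-en-1-ol
Product: 14 (E)-2,5-diiodopent-2-ene
Conditions: I2, PPh3, imidazole, CH2Cl2, 0 °C → rt
Reagents that add atoms: iodine, II
Why: Appel iodination of the primary alcohol; the vinylic iodide is inert.

Step 10
Reactants: 14 (E)-2,5-diiodopent-2-ene; 15 triethyl phosphonoacetate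
Product: 16 ethyl (E)-2-(diethoxyphosphoryl)-6-iodohept-5-enoate (racemic at C2)
Conditions: NaH, DMF, 0 °C; then 14, rt → 50 °C (15 in excess)
Reagents that add atoms: none
Why: C-alkylation of the stabilised phosphonoacetate anion by SN2 at the primary iodide; excess anion should limit dialkylation and the weakly basic nucleophile should limit elimination.

Step 11
Reactants: 16 ethyl (E)-2-(diethoxyphosphoryl)-6-iodohept-5-enoate; 11 5-[(S)-4-benzyl-2-oxooxazolidin-3-yl]-5-oxopentanal
Product: 17 ethyl (2E)-7-[(S)-4-benzyl-2-oxooxazolidin-3-yl]-2-[(E)-4-iodopent-3-en-1-yl]-7-oxohept-2-enoate (fragment B)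
Conditions: NaH, THF, 0 °C; then 11, −20 °C → rt
Reagents that add atoms: none
Why: Horner–Wadsworth–Emmons olefination of an α-substituted phosphonoacetate should favour the (E)-enoate (ester trans to C6, C6 cis to C9), the thermodynamically preferred isomer; any (Z)-isomer is removed by chromatography.

Step 12
Reactants: 17 fragment B; 7 fragment A
Product: 18 (S)-4-benzyl-3-[(2S,3R,5R)-2-[(3E,7E)-4-(ethoxycarbonyl)-8-iodonona-3,7-dien-1-yl]-3-hydroxy-5-(prop-1-en-2-yl)-7-(4,4,5,5-tetramethyl-1,3,2-dioxaborolan-2-yl)heptanoyl]oxazolidin-2-one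
Conditions: Bu2BOTf, iPr2NEt, CH2Cl2, −78 → 0 °C; then 7, −78 → 0 °C; pH 7 buffer/MeOH work-up without peroxide
Reagents that add atoms: none
Why: Evans syn-aldol: the (Z)-dibutylboron enolate reacts through a Zimmerman–Traxler chair on the face away from the benzyl group and should set C3 (R) and C4 (S at this stage) syn, independent of the remote C1 centre; peroxide is omitted to spare the C–B bond.

Step 13
Reactants: 18 syn-aldol adduct
Product: 21 ethyl (2E,6R)-6-[(2R,4R)-5,5-dimethyl-4-[2-(4,4,5,5-tetramethyl-1,3,2-dioxaborolan-2-yl)ethyl]oxolan-2-yl]-7-hydroxy-2-[(E)-4-iodopent-3-en-1-yl]hept-2-enoate, via alkylmercury acetate 19 (not isolated), via oxolane imide 20 (not isolated)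
Conditions: Hg(OAc)2 (1.05 equiv), THF, 0 °C; then NaBH4, THF/H2O, 0 °C → rt
Reagents that add atoms: none
Why: Intramolecular alkoxymercuration of the 1,1-disubstituted olefin by the C3 hydroxyl (Markovnikov, 5-exo; C1 and C3 are already set, so the 2,4-cis oxolane follows) and then NaBH4, which demercurates C16 to the second methyl and reductively cleaves the N-acyloxazolidinone to the C18 alcohol.

Step 14
Reactants: 21 oxolane hydroxy ester
Product: 22 (2E,6R)-6-[(2R,4R)-5,5-dimethyl-4-[2-(4,4,5,5-tetramethyl-1,3,2-dioxaborolan-2-yl)ethyl]oxolan-2-yl]-2-[(E)-4-iodopent-3-en-1-yl]hept-2-ene-1,7-diol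
Conditions: DIBAL-H (4 equiv), CH2Cl2, −78 °C; aq. Rochelle salt
Reagents that add atoms: none
Why: DIBAL-H 1,2-reduction of the unsaturated ester to the C19 allylic alcohol; vinylic iodide and boronate should be inert at −78 °C.

Step 15
Reactants: 22 diol
Product: 23 bis(tert-butyldimethylsilyl) ether of 22 (O18 and O19 silylated; seco compound)
Conditions: TBSCl, imidazole, DMF, rt
Reagents that add atoms: tert-butyldimethylsilyl chloride, CC(C)(C)[Si](C)(C)Cl
Why: Silylation of both primary alcohols removes every acidic or electrophilic group ahead of the organolithium step.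

Step 16
Reactants: 23 seco compound ((E)-12-iodoalkene, C13–Bpin)
Product: 27 (1R,3R,4R,7E,11Z)-18,19-bis(tert-butyldimethylsilyloxy)-3,15-epoxycembra-7,11-diene, via alkenyllithium 24 (not isolated), via cyclic boronate complex 25 (not isolated), via iodoboronic ester 26 (not isolated)
Conditions: t-BuLi (2.05 equiv) added to 23 at 1 mM, THF/Et2O, −78 → −40 °C; then I2 (1.1 equiv), THF, −78 °C; then NaOMe, MeOH, −78 °C → rt
Reagents that add atoms: none
Why: Proposed new method: iodine–lithium exchange at the (E)-iodoalkene gives alkenyllithium 24, which adds to the pendant pinacol boronate to form the 15-membered boronate complex 25; iodine then forms an iodonium ion at C11=C12 that triggers the anti 1,2-shift of C13 from boron to C12 (26), and methoxide induces anti elimination of boron and iodide. The closest known reaction is the intermolecular Zweifel olefination of alkenyllithiums with alkyl pinacol boronates (I2, NaOMe), and halogen–lithium exchange run in the presence of a boron ester (in situ quench) indicates that exchange can outpace attack of the alkyllithium at boron. The 14-membered carbocycle is closed in the 1,2-metallate shift as a ring contraction of the 15-membered boracycle, boron leaving as MeOBpin, so the entropically costly event is a fast B–C complexation at high dilution and not a C–C bond formation. No stereocentre survives: C11 and C12 of 26 are transient, and anti shift followed by anti elimination converts the (E)-iodoalkene with inversion into the (11Z)-olefin, C13 ending cis to C10. The step needs intramolecular complexation over oligomerisation (1 mM, with the cis-oxolane and the C7=C8 olefin as turn elements), exchange at iodine over attack at boron (the second equivalent of t-BuLi is consumed by t-BuI), and iodination of the electron-rich alkenylboronate rather than of C7=C8 (1.1 equiv I2 at −78 °C).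

Step 17
Reactants: 27 bis-silyl macrocycle
Product: 28 (1R,3R,4R,7E,11Z)-3,15-epoxycembra-7,11-diene-18,19-diol
Conditions: TBAF, THF, 0 °C → rt
Reagents that add atoms: none
Why: Fluoride cleaves both primary silyl ethers.

Step 18
Reactants: 28 macrocyclic diol
Product: 29 (1R,3R,4R,7E,11Z)-18-hydroxy-3,15-epoxycembra-7,11-dien-19-al
Conditions: MnO2, CH2Cl2, rt
Reagents that add atoms: none
Why: MnO2 oxidises only the allylic primary alcohol, and the (E)-enal (CHO trans to C6) is the stable geometry and should be retained.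

Step 19
Reactants: 29 hydroxy enal; 30 allyl hydrogen malonate
Product: 31 allyl [(1R,3R,4R,7E,11Z)-19-oxo-3,15-epoxycembra-7,11-dien-18-yl] malonate
Conditions: EDC·HCl, DMAP (10 mol%), CH2Cl2, 0 °C
Reagents that add atoms: none
Why: Steglich-type esterification of the remaining primary alcohol with a malonic half ester, so that no strongly acidic active-methylene compound meets the enal.

Step 20
Reactants: 31 allyl malonate
Product: 32 3-{[(1R,3R,4R,7E,11Z)-19-oxo-3,15-epoxycembra-7,11-dien-18-yl]oxy}-3-oxopropanoic acid (CNP0170412.1)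
Conditions: Pd(PPh3)4 (5 mol%), sodium 4-toluenesulfinate, THF/MeOH, rt; dilute HCl work-up
Reagents that add atoms: none
Why: Tsuji–Trost deallylation transfers the allyl group to the sulfinate under neutral conditions that should leave the enal, both olefins and the alkyl malonate ester intact.

**Compound list**
1 | 5,6-dihydro-2H-pyran-2-one | O=C1C=CCCO1 | starting material
2 | isopropenylboronic acid pinacol ester | CC(=C)B1OC(C)(C)C(C)(C)O1 | starting material
3 | (R)-4-(prop-1-en-2-yl)oxan-2-one | O=C1C[C@@H](CCO1)C(C)=C | intermediate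
4 | (3R)-5-hydroxy-N-methoxy-N-methyl-3-(prop-1-en-2-yl)pentanamide | CON(C)C(=O)C[C@@H](CCO)C(C)=C | intermediate
5 | (3S)-5-iodo-N-methoxy-N-methyl-3-(prop-1-en-2-yl)pentanamide | CON(C)C(=O)C[C@@H](CCI)C(C)=C | intermediate
6 | (3R)-N-methoxy-N-methyl-3-(prop-1-en-2-yl)-5-(4,4,5,5-tetramethyl-1,3,2-dioxaborolan-2-yl)pentanamide | CON(C)C(=O)C[C@@H](CCB1OC(C)(C)C(C)(C)O1)C(C)=C | intermediate
7 | (3R)-3-(prop-1-en-2-yl)-5-(4,4,5,5-tetramethyl-1,3,2-dioxaborolan-2-yl)pentanal (fragment A) | O=CC[C@@H](CCB1OC(C)(C)C(C)(C)O1)C(C)=C | intermediate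
8 | (S)-4-benzyloxazolidin-2-one | O=C1N[C@@H](Cc2ccccc2)CO1 | starting material
9 | hex-5-enoyl chloride | C=CCCCC(=O)Cl | starting material
10 | (S)-4-benzyl-3-(hex-5-enoyl)oxazolidin-2-one | C=CCCCC(=O)N1[C@@H](Cc2ccccc2)COC1=O | intermediate
11 | 5-[(S)-4-benzyl-2-oxooxazolidin-3-yl]-5-oxopentanal | O=CCCCC(=O)N1[C@@H](Cc2ccccc2)COC1=O | intermediate
12 | pent-3-yn-1-ol | CC#CCCO | starting material
13 | (E)-4-iodopent-3-en-1-ol | C/C(I)=C\CCO | intermediate
14 | (E)-2,5-diiodopent-2-ene | C/C(I)=C\CCI | intermediate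
15 | triethyl phosphonoacetate | CCOC(=O)CP(=O)(OCC)OCC | starting material
16 | ethyl (E)-2-(diethoxyphosphoryl)-6-iodohept-5-enoate | CCOC(=O)C(CC/C=C(/I)C)P(=O)(OCC)OCC | intermediate
17 | ethyl (2E)-7-[(S)-4-benzyl-2-oxooxazolidin-3-yl]-2-[(E)-4-iodopent-3-en-1-yl]-7-oxohept-2-enoate (fragment B) | C/C(I)=C\CC/C(C(=O)OCC)=C\CCCC(=O)N1[C@@H](Cc2ccccc2)COC1=O | intermediate
18 | (S)-4-benzyl-3-[(2S,3R,5R)-2-[(3E,7E)-4-(ethoxycarbonyl)-8-iodonona-3,7-dien-1-yl]-3-hydroxy-5-(prop-1-en-2-yl)-7-(4,4,5,5-tetramethyl-1,3,2-dioxaborolan-2-yl)heptanoyl]oxazolidin-2-one | C/C(I)=C\CC/C(C(=O)OCC)=C\CC[C@H](C(=O)N1[C@@H](Cc2ccccc2)COC1=O)[C@H](O)C[C@@H](CCB3OC(C)(C)C(C)(C)O3)C(C)=C | intermediate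
19 | alkylmercury acetate: 18 cyclised to the oxolane (O–C15), C15 bearing CH3 and CH2HgOAc (both C15 epimers) | C/C(I)=C\CC/C(C(=O)OCC)=C\CC[C@H](C(=O)N1[C@@H](Cc2ccccc2)COC1=O)[C@H]3C[C@@H](CCB4OC(C)(C)C(C)(C)O4)C(C)(C[Hg]OC(C)=O)O3 | intermediate (not isolated)
20 | oxolane imide: demercurated 19 (5,5-dimethyloxolane, auxiliary still on C18) | C/C(I)=C\CC/C(C(=O)OCC)=C\CC[C@H](C(=O)N1[C@@H](Cc2ccccc2)COC1=O)[C@H]3C[C@@H](CCB4OC(C)(C)C(C)(C)O4)C(C)(C)O3 | intermediate (not isolated)
21 | ethyl (2E,6R)-6-[(2R,4R)-5,5-dimethyl-4-[2-(4,4,5,5-tetramethyl-1,3,2-dioxaborolan-2-yl)ethyl]oxolan-2-yl]-7-hydroxy-2-[(E)-4-iodopent-3-en-1-yl]hept-2-enoate | C/C(I)=C\CC/C(C(=O)OCC)=C\CC[C@H](CO)[C@H]1C[C@@H](CCB2OC(C)(C)C(C)(C)O2)C(C)(C)O1 | intermediate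
22 | (2E,6R)-6-[(2R,4R)-5,5-dimethyl-4-[2-(4,4,5,5-tetramethyl-1,3,2-dioxaborolan-2-yl)ethyl]oxolan-2-yl]-2-[(E)-4-iodopent-3-en-1-yl]hept-2-ene-1,7-diol | C/C(I)=C\CC/C(CO)=C\CC[C@H](CO)[C@H]1C[C@@H](CCB2OC(C)(C)C(C)(C)O2)C(C)(C)O1 | intermediate
23 | bis(tert-butyldimethylsilyl) ether of 22 (seco compound) | C/C(I)=C\CC/C(CO[Si](C)(C)C(C)(C)C)=C\CC[C@H](CO[Si](C)(C)C(C)(C)C)[C@H]1C[C@@H](CCB2OC(C)(C)C(C)(C)O2)C(C)(C)O1 | intermediate
24 | alkenyllithium: 23 with lithium in place of iodine at C12 | C/C([Li])=C\CC/C(CO[Si](C)(C)C(C)(C)C)=C\CC[C@H](CO[Si](C)(C)C(C)(C)C)[C@H]1C[C@@H](CCB2OC(C)(C)C(C)(C)O2)C(C)(C)O1 | intermediate (not isolated)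
25 | lithium salt of the 15-membered cyclic alkenyl(alkyl)pinacolboronate complex (boron bonded to C12 and C13) | [Li+].C/C1=C\CC/C(CO[Si](C)(C)C(C)(C)C)=C\CC[C@H](CO[Si](C)(C)C(C)(C)C)[C@H]2C[C@@H](CC[B-]13OC(C)(C)C(C)(C)O3)C(C)(C)O2 | intermediate (not isolated)
26 | 11-iodo-12-(pinacolboryl) 14-membered carbocycle (iodine on C11 anti to the new C12–C13 bond; one of the two facial diastereomers drawn) | C[C@@]1(B2OC(C)(C)C(C)(C)O2)[C@@H](I)CC/C(CO[Si](C)(C)C(C)(C)C)=C\CC[C@H](CO[Si](C)(C)C(C)(C)C)[C@H]3C[C@@H](CC1)C(C)(C)O3 | intermediate (not isolated)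
27 | (1R,3R,4R,7E,11Z)-18,19-bis(tert-butyldimethylsilyloxy)-3,15-epoxycembra-7,11-diene | C/C1=C/CC/C(CO[Si](C)(C)C(C)(C)C)=C\CC[C@H](CO[Si](C)(C)C(C)(C)C)[C@H]2C[C@@H](CC1)C(C)(C)O2 | intermediate
28 | (1R,3R,4R,7E,11Z)-3,15-epoxycembra-7,11-diene-18,19-diol | C/C1=C/CC/C(CO)=C\CC[C@H](CO)[C@H]2C[C@@H](CC1)C(C)(C)O2 | intermediate
29 | (1R,3R,4R,7E,11Z)-18-hydroxy-3,15-epoxycembra-7,11-dien-19-al | C/C1=C/CC/C(C=O)=C\CC[C@H](CO)[C@H]2C[C@@H](CC1)C(C)(C)O2 | intermediate
30 | allyl hydrogen malonate | OC(=O)CC(=O)OCC=C | starting material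
31 | allyl [(1R,3R,4R,7E,11Z)-19-oxo-3,15-epoxycembra-7,11-dien-18-yl] malonate | C/C1=C/CC/C(C=O)=C\CC[C@H](COC(=O)CC(=O)OCC=C)[C@H]2C[C@@H](CC1)C(C)(C)O2 | intermediate
32 | 3-{[(1R,3R,4R,7E,11Z)-19-oxo-3,15-epoxycembra-7,11-dien-18-yl]oxy}-3-oxopropanoic acid (CNP0170412.1) | C/C1=C/CC/C(C=O)=C\CC[C@H](COC(=O)CC(=O)O)[C@H]2C[C@@H](CC1)C(C)(C)O2 | target

**Totals**
Total step count: 20. Longest linear sequence: 14 steps (steps 1–5, then 12–20).

**Steps most likely to fail**

Step 16 (ring-contractive boronate rearrangement). t-BuLi may attack boron before the iodine–lithium exchange is complete, the alkenyllithium may complex a boronate of a second molecule and give oligomers, or iodine may add to C7=C8. The fallback makes the same C12–C13 bond with retention by a B-alkyl Suzuki–Miyaura macrocyclisation and therefore needs the (Z)-iodoalkene series. It sets out from triethyl phosphonoacetate 15, uses aldehydes 11 and 7 as in the main route, and returns at diol 28. 3-(tert-Butyldimethylsilyloxy)propanal is olefinated with Ph3P=C(I)CH3 (from ethyltriphenylphosphonium iodide, n-BuLi, I2, NaHMDS, THF, −78 °C; Stork–Zhao-type) to give (Z)-tert-butyl[(4-iodopent-3-en-1-yl)oxy]dimethylsilane F1. TBAF should give (Z)-4-iodopent-3-en-1-ol F2, and I2/PPh3/imidazole (Z)-2,5-diiodopent-2-ene F3. Alkylation of 15 (NaH, DMF) should give ethyl (Z)-2-(diethoxyphosphoryl)-6-iodohept-5-enoate F4, and HWE reaction with 11 the (Z)-iodoalkene isomer of fragment B F5. Evans aldol reaction with 7 should give the (Z)-iodoalkene aldol adduct F6. Hg(OAc)2 then NaBH4 should proceed through the alkylmercury acetate F7 and the oxolane imide F8 to the (Z)-iodoalkene oxolane hydroxy ester F9. PdCl2(dppf), Cs2CO3, DMF/THF/H2O, 60 °C, at 1 mM by slow addition, should close the ring to ethyl (1R,3R,4R,7E,11Z)-18-hydroxy-3,15-epoxycembra-7,11-dien-19-oate F10, and DIBAL-H (CH2Cl2, −78 °C) should give 28.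

Step 1 (rhodium-catalysed 1,4-addition). Transmetalation of the 1,1-disubstituted alkenylboron may be slow, protodeboronation or hydrolytic opening of the lactone in aqueous base may compete, or facial selectivity may be low. The fallback uses auxiliary control; it sets out from oxazolidinone 8 and returns at lactone 3. Doebner condensation of 3-(tert-butyldimethylsilyloxy)propanal with malonic acid (pyridine, piperidine) should give (E)-5-[(tert-butyldimethylsilyl)oxy]pent-2-enoic acid F11. Its pivaloyl mixed anhydride (PivCl, Et3N) and lithiated 8 should give (S)-4-benzyl-3-[(E)-5-[(tert-butyldimethylsilyl)oxy]pent-2-enoyl]oxazolidin-2-one F12. Isopropenylmagnesium bromide with CuBr·SMe2 (THF, −78 → −20 °C) should add to the chelated syn-s-cis enoyl imide on the face away from the benzyl group to give (S)-4-benzyl-3-[(3R)-5-[(tert-butyldimethylsilyl)oxy]-3-(prop-1-en-2-yl)pentanoyl]oxazolidin-2-one F13. TBAF (THF) removes the silyl group, and the alkoxide should lactonise with release of 8 to give 3.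

Step 13 (alkoxymercuration, demercuration and auxiliary cleavage in one flask). Mercury may exchange with the C–B bond, demercuration may revert to the olefin, or borohydride cleavage of the imide may be incomplete. The fallback separates the two events and avoids mercury; it sets out from 18 and returns at 21. Hydrogen-atom-transfer hydroalkoxylation (Co(salen) catalyst, N-fluoro-2,4,6-trimethylpyridinium tetrafluoroborate, 1,1,3,3-tetramethyldisiloxane, PhCF3, rt; Mukaiyama-type) should close the oxolane through the C15 tertiary radical and cation to give oxolane imide 20, now isolated. LiBH4, MeOH, THF, 0 °C should then remove the auxiliary to give 21.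

**Further compounds**
F1 | step 16 | (Z)-tert-butyl[(4-iodopent-3-en-1-yl)oxy]dimethylsilane | C/C(I)=C/CCO[Si](C)(C)C(C)(C)C
F2 | step 16 | (Z)-4-iodopent-3-en-1-ol | C/C(I)=C/CCO
F3 | step 16 | (Z)-2,5-diiodopent-2-ene | C/C(I)=C/CCI
F4 | step 16 | ethyl (Z)-2-(diethoxyphosphoryl)-6-iodohept-5-enoate | CCOC(=O)C(CC/C=C(\I)C)P(=O)(OCC)OCC
F5 | step 16 | ethyl (2E)-7-[(S)-4-benzyl-2-oxooxazolidin-3-yl]-2-[(Z)-4-iodopent-3-en-1-yl]-7-oxohept-2-enoate | C/C(I)=C/CC/C(C(=O)OCC)=C\CCCC(=O)N1[C@@H](Cc2ccccc2)COC1=O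
F6 | step 16 | (Z)-iodoalkene isomer of aldol adduct 18 | C/C(I)=C/CC/C(C(=O)OCC)=C\CC[C@H](C(=O)N1[C@@H](Cc2ccccc2)COC1=O)[C@H](O)C[C@@H](CCB3OC(C)(C)C(C)(C)O3)C(C)=C
F7 | step 16 | (Z)-iodoalkene isomer of alkylmercury acetate 19 | C/C(I)=C/CC/C(C(=O)OCC)=C\CC[C@H](C(=O)N1[C@@H](Cc2ccccc2)COC1=O)[C@H]3C[C@@H](CCB4OC(C)(C)C(C)(C)O4)C(C)(C[Hg]OC(C)=O)O3
F8 | step 16 | (Z)-iodoalkene isomer of oxolane imide 20 | C/C(I)=C/CC/C(C(=O)OCC)=C\CC[C@H](C(=O)N1[C@@H](Cc2ccccc2)COC1=O)[C@H]3C[C@@H](CCB4OC(C)(C)C(C)(C)O4)C(C)(C)O3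
F9 | step 16 | (Z)-iodoalkene isomer of oxolane hydroxy ester 21 | C/C(I)=C/CC/C(C(=O)OCC)=C\CC[C@H](CO)[C@H]1C[C@@H](CCB2OC(C)(C)C(C)(C)O2)C(C)(C)O1
F10 | step 16 | ethyl (1R,3R,4R,7E,11Z)-18-hydroxy-3,15-epoxycembra-7,11-dien-19-oate | C/C1=C/CC/C(C(=O)OCC)=C\CC[C@H](CO)[C@H]2C[C@@H](CC1)C(C)(C)O2
F11 | step 1 | (E)-5-[(tert-butyldimethylsilyl)oxy]pent-2-enoic acid | O=C(O)/C=C/CCO[Si](C)(C)C(C)(C)C
F12 | step 1 | (S)-4-benzyl-3-[(E)-5-[(tert-butyldimethylsilyl)oxy]pent-2-enoyl]oxazolidin-2-one | O=C(/C=C/CCO[Si](C)(C)C(C)(C)C)N1[C@@H](Cc2ccccc2)COC1=O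
F13 | step 1 | (S)-4-benzyl-3-[(3R)-5-[(tert-butyldimethylsilyl)oxy]-3-(prop-1-en-2-yl)pentanoyl]oxazolidin-2-one | O=C(C[C@@H](CCO[Si](C)(C)C(C)(C)C)C(C)=C)N1[C@@H](Cc2ccccc2)COC1=O
F0 | step 13 | none | none
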